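**Retrosynthetic overview**
1. Target 13 (31-membered lactone) ⇐ unsaturated thiophene-bridged macrolide 12: one Raney Ni operation removes sulfur, turning the four thiophene carbons into C16–C19 as (CH2)4, and saturates C10=C11.
2. 12 ⇐ acyclic diene ester 11 by ring-closing metathesis; this is the only ring-forming step.
3. 11 ⇐ alcohol 9 + undec-10-enoyl chloride 10 (ester bond).
4. 9 ⇐ thiophene 1 + 6-bromohex-1-ene 2 + 11-bromoundecan-1-ol 3 by one-pot 2,5-dilithiation/alkylation.
5. Ring order: thiophene ring (bought) → macrocycle around it (metathesis) → thiophene ring destroyed last.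

Assumption: the SMILES is read as one ester C=O, 29 CH2 groups and one ring oxygen (oxacyclohentriacontan-2-one, C30H58O2); the molecule is achiral, so there is no stereocentre or enantiomer to control.

Carbon bookkeeping for the lactone: C1–C10 from 10, C11–C15 from 2, C16–C19 from thiophene, C20–C30 and the ring oxygen from 3 (10 + 5 + 4 + 11 = 30).

**Step 1**
Reactants: 1 thiophene; 2 6-bromohex-1-ene; 3 11-bromoundecan-1-ol
Product: 9 11-[5-(hex-5-en-1-yl)thiophen-2-yl]undecan-1-ol, via 2-thienyllithium 4 (not isolated), via 2-(hex-5-en-1-yl)thiophene 5 (not isolated), via 5-(hex-5-en-1-yl)-2-thienyllithium 6 (not isolated), via lithium 11-bromoundecan-1-olate 7 (not isolated), via product lithium alkoxide 8 (not isolated)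
Conditions: 1 (1.0 eq), n-BuLi (1.0 eq), THF, −78 to 0 °C; 2 (1.05 eq), 0 °C to rt; n-BuLi (1.0 eq), −78 to 0 °C; 7 (0.8 eq, from 3 + n-BuLi, THF, −78 °C), rt to 50 °C; H2O
Reagents that add atoms: none
Why: Two consecutive α-lithiation/SN2 alkylations of thiophene in one pot (the 2-H and then the 5-H are the most acidic ring protons, and 2-thienyllithiums alkylate primary bromides) install both chains, while the hydroxyl of 3 is masked in situ as lithium alkoxide 7, which is too poor a nucleophile in THF to compete; no stereocentre is formed.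

**Step 2**
Reactants: 9 11-[5-(hex-5-en-1-yl)thiophen-2-yl]undecan-1-ol; 10 undec-10-enoyl chloride
Product: 11 11-[5-(hex-5-en-1-yl)thiophen-2-yl]undecyl undec-10-enoate
Conditions: Et3N, DMAP (cat.), CH2Cl2, 0 °C to rt
Reagents that add atoms: none
Why: DMAP-catalysed acylation (nucleophilic acyl substitution) of an unhindered primary alcohol by an acid chloride is essentially quantitative, and thiophene and both terminal alkenes are inert; no stereocentre is formed.

**Step 3**
Reactants: 11 11-[5-(hex-5-en-1-yl)thiophen-2-yl]undecyl undec-10-enoate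
Product: 12 13-oxa-32-thiabicyclo[27.2.1]dotriaconta-1(31),23,29-trien-14-one (E/Z mixture at C23=C24; the 2,5-thiophene-bridged macrolide)
Conditions: second-generation Grubbs catalyst RuCl2(=CHPh)(H2IMes)(PCy3) (5 mol %), 1,4-benzoquinone (10 mol %), CH2Cl2 (2 mM), 40 °C
Reagents that add atoms: none
Why: Ring-closing olefin metathesis of two unhindered terminal alkenes at high dilution closes the strain-free large ring with loss of ethene, a 2,5-dialkylthiophene does not poison the ruthenium carbene, benzoquinone suppresses Ru–H olefin migration (which would give ring-contracted homologues), and the E/Z ratio is irrelevant because the alkene is reduced in step 4.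

**Step 4**
Reactants: 12 13-oxa-32-thiabicyclo[27.2.1]dotriaconta-1(31),23,29-trien-14-one
Product: 13 oxacyclohentriacontan-2-one (triacontan-30-olide, the target)
Conditions: Raney Ni (grade W-2, washed neutral, ca. 10 wt eq), H2 (1 atm), THF/EtOH 4:1, 50 °C
Reagents that add atoms: none
Why: Raney nickel reductive desulfurization (hydrodesulfurization) of the 2,5-dialkylthiophene destroys the aromatic ring and leaves its four carbons as a (CH2)4 segment while the same hydrogen-loaded nickel surface hydrogenates the C23=C24 alkene, and the remote unactivated lactone is inert on neutral nickel; no stereocentre is formed.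

**Compound list**
1 | thiophene | c1ccsc1 | starting material
2 | 6-bromohex-1-ene | C=CCCCCBr | starting material
3 | 11-bromoundecan-1-ol | OCCCCCCCCCCCBr | starting material
4 | 2-thienyllithium | [Li]c1cccs1 | intermediate
5 | 2-(hex-5-en-1-yl)thiophene | C=CCCCCc1cccs1 | intermediate
6 | 5-(hex-5-en-1-yl)-2-thienyllithium | [Li]c1ccc(CCCCC=C)s1 | intermediate
7 | lithium 11-bromoundecan-1-olate | [Li+].[O-]CCCCCCCCCCCBr | intermediate
8 | lithium 11-[5-(hex-5-en-1-yl)thiophen-2-yl]undecan-1-olate | [Li+].[O-]CCCCCCCCCCCc1ccc(CCCCC=C)s1 | intermediate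
9 | 11-[5-(hex-5-en-1-yl)thiophen-2-yl]undecan-1-ol | OCCCCCCCCCCCc1ccc(CCCCC=C)s1 | intermediate
10 | undec-10-enoyl chloride | C=CCCCCCCCCC(=O)Cl | starting material
11 | 11-[5-(hex-5-en-1-yl)thiophen-2-yl]undecyl undec-10-enoate | C=CCCCCCCCCC(=O)OCCCCCCCCCCCc1ccc(CCCCC=C)s1 | intermediate
12 | 13-oxa-32-thiabicyclo[27.2.1]dotriaconta-1(31),23,29-trien-14-one (E/Z mixture, E isomer drawn) | O=C1CCCCCCCC/C=C/CCCCc2ccc(CCCCCCCCCCCO1)s2 | intermediate
13 | oxacyclohentriacontan-2-one (achiral) | O=C1CCCCCCCCCCCCCCCCCCCCCCCCCCCCCO1 | target

**Totals**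
Total step count: 4. Longest linear sequence: 4 steps (from thiophene 1).

**Three steps most likely to fail, with fallbacks**

Step 1 (one-pot unsymmetrical dialkylation with an unprotected bromo alkoxide). The risks are lithium–hydrogen scrambling, which gives symmetric dialkylthiophenes, and sluggish alkylation by the aggregated alkoxide 7. The fallback sets out from 1, 2 and 3 and returns at 9, using a stepwise, protecting-group route with isolation. Alkylate 4 (from excess 1 and n-BuLi) with 2 and isolate 2-(hex-5-en-1-yl)thiophene 5 by distillation. Protect 3 with 3,4-dihydro-2H-pyran and PPTS to give 2-[(11-bromoundecyl)oxy]oxane F1. Lithiate 5 (n-BuLi, THF, 0 °C) and alkylate with F1 to give 2-({11-[5-(hex-5-en-1-yl)thiophen-2-yl]undecyl}oxy)oxane F2. Cleave the acetal (PPTS, MeOH, 50 °C) to give 9.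

Step 3 (metathesis closure of the large ring). The risks are oligomerization and olefin migration. The fallback sets out from 9 and returns at 12, moving the ring-closing bond from C=C to the ester C–O. Cross-metathesize 9 with excess methyl undec-10-enoate (second-generation Grubbs catalyst, CH2Cl2, 40 °C, no dilution needed) to give methyl 15-[5-(11-hydroxyundecyl)thiophen-2-yl]pentadec-10-enoate F3. Saponify (LiOH, THF/H2O, then dilute HCl) to 15-[5-(11-hydroxyundecyl)thiophen-2-yl]pentadec-10-enoic acid F4. Close the ring by Yamaguchi macrolactonization (2,4,6-trichlorobenzoyl chloride, Et3N, THF; then slow addition to DMAP in toluene, 80 °C) to give 12.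

Step 4 (global Raney Ni reduction on the macrolide). The risks are incomplete sulfur removal or residual unsaturation, ester cleavage on basic nickel, and adsorption of the waxy product. The fallback sets out from 12 and returns at 13, doing the dearomatization on the opened chain where ester stability no longer matters. Heat 12 with Raney Ni in KOH/EtOH/H2O under H2 at 80 °C (saponification, then desulfurization and hydrogenation of the soluble carboxylate). Acidify to give 30-hydroxytriacontanoic acid F5. Relactonize under Yamaguchi high-dilution conditions to give 13.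

**Further compounds**
F1 | step 1 | 2-[(11-bromoundecyl)oxy]oxane (racemic acetal) | BrCCCCCCCCCCCOC1CCCCO1
F2 | step 1 | 2-({11-[5-(hex-5-en-1-yl)thiophen-2-yl]undecyl}oxy)oxane (racemic acetal) | C=CCCCCc1ccc(CCCCCCCCCCCOC2CCCCO2)s1
F3 | step 3 | methyl 15-[5-(11-hydroxyundecyl)thiophen-2-yl]pentadec-10-enoate (E/Z mixture, E drawn) | COC(=O)CCCCCCCC/C=C/CCCCc1ccc(CCCCCCCCCCCO)s1
F4 | step 3 | 15-[5-(11-hydroxyundecyl)thiophen-2-yl]pentadec-10-enoic acid (E/Z mixture, E drawn) | OC(=O)CCCCCCCC/C=C/CCCCc1ccc(CCCCCCCCCCCO)s1
F5 | step 4 | 30-hydroxytriacontanoic acid | OCCCCCCCCCCCCCCCCCCCCCCCCCCCCCC(=O)O
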